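The readings are calculated from invented constants; scatter was added.

The ratio of two clocks carries this reckoning, worked with the fraction of Z left.

| setting | autumn | noon | winter | flask |
|---|---|---|---|---|
| Z | 0.22 M | 0.22 M | 0.22 M | 0.22 M |
| L | 0.209 M | 0.209 M | 0.209 M | 0.209 M |
| E | 3.5 mM | 3.5 mM | 7 mM | 3.5 mM |
| G | 1.5 mM | 2.4 mM | 1.1 mM | 1.1 mM |
| remark | run made earlier | run made earlier | run made earlier |  |

| run | time / min | J / % | Z / % |
|---|---|---|---|
| autumn | 2.50 | 0.4 | 46.3 |
| autumn | 6.00 | 3.3 | 14.5 |
| autumn | 12.0 | 7.3 | 1.2 |
| autumn | 20.0 | 12.2 | 0 |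
| noon | 5.00 | 4.6 | 19.9 |
| noon | 10.0 | 7.4 | 4.4 |
| noon | 15.0 | 11.5 | 0.1 |
| noon | 20.0 | 13.5 | 1.6 |
| winter | 1.33 | 0 | 45.0 |
| winter | 3.00 | 0.1 | 16.3 |
| winter | 8.00 | 5.9 | 1.5 |
| winter | 20.0 | 11.7 | 1.1 |

(scatter of a reading: 1 percentage point)

- factor on the rate of making J when 5.0% of the Z are converted if E is charged twice over
- factor on the rate when 5.0% of the Z are converted if E is charged at 20 mM instead

- "the catalyst" is E with its forms; G is a second catalyst

The autumn run, with the flask's E, leaves 14.5% of Z at 6.00 min, so the feed clock reads 0.322 /min; the winter run, with E doubled, reads about twice as fast. Converted Z stands first as a pool. The readings of the winter run, with the flask's G, show 0.00530 /min of that pool turning into J between 8.00 min and 20.0 min. Drain over feed is the clock ratio, 0.0165.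

My reckoning takes the drain as free of E; the winter run differs from the autumn and noon runs in G as well as in E. At 5.0% of Z converted, the pool is that fraction less the J made. More E reaches that point sooner, so the factor on the rate has the lower bound 1. Taking the pool at its full 5.0% over the whole time overstates the J made, which gives the upper bound 1.001. Integrating over the fraction left puts the J made at 0.0426% of the converted Z, so the factors tighten to 1.000 for doubled E and 1.000 at 20 mM.

The forecast, reading the conversion as J made and not as Z lost, gives 1.05 and 1.1, both above the bracket: “I expect factors near 1”.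

    Z + E → E + Q (k = 1.50 /M/s)
    2 G ⇌ X, settled at all times (K = 6.80 × 10⁵ /M)
    E → D (k = 1.40 × 10⁻⁶ /s)
    L + G + Q → G + J (k = 20.0 /M²/s)

The flask gives 1.00 and 1.00, and the forecast stands within the margins. The pool is Q. The flask's rate at 3.82 min, with 0.7 of Z converted, is 14 times that at 5.0%; the clock ratio reckons 13.8. In the winter run the clock ratio becomes 0.00823, which gives 0.804% of J at 3.00 min, where the reading is 0.1%.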